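The runs were computed with constants of no real substance; the scatter is artificial.

Take a small charge of substrate in a closed, stirred flask held at one temperature, and before asking how much target it gives, count how many half-lives of substrate the asked time holds: the count tells whether the flask has finished, and a finished flask holds a share.

| flask | substrate | temperature | remark | time |
|---|---|---|---|---|
| west | 0.025 M | −5 °C | run made earlier |  |
| east | 0.038 M | 28 °C | run made earlier |  |
| oak | 0.050 M | 40 °C |  | 5.0 min |
| larch | 0.050 M | 0 °C |  | 5.0 min |
| ash | 0.050 M | 20 °C |  | 5.0 min |
| birch | 0.050 M | −20 °C |  | 5.0 min |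

| run | time / min | target / % | substrate / % |
|---|---|---|---|
| west | 8.00 | 12.3 | 55.2 |
| west | 15.0 | 16.2 | 34.1 |
| west | 25.0 | 22.3 | 17.0 |
| west | 30.0 | 23.6 | 12.6 |
| east | 0.833 | 27.8 | 21.9 |
| east | 2.00 | 33.8 | 3.0 |
| east | 4.00 | 34.6 | 0 |
| east | 5.00 | 36.2 | 0 |

(standard deviation of a reading: 1 percentage point)

- in a conversion other conformer counts as not yet reacted
- a reading or a percentage of target counts all its forms, free or not

* the flask that comes out highest in amount of target, in percent of the substrate charged, or "all alike" when all lie within 1.5 percentage points (oak / larch / ash / birch / all alike)
* target at the end, in percent of the substrate charged, oak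
* target at the end, in percent of the substrate charged, larch
* target at the end, in percent of the substrate charged, ash
* target at the end, in percent of the substrate charged, birch

Look first at the east run, where two numbers seem not to go together: substrate reads 0% at 4.00 min, yet target reads 36.2% at 5.00 min. From the first east reading reckon a half-life of 0.380 min, so that last reading lies 13.2 half-lives in, and the flask had simply finished. Then read target per substrate consumed in the west run, 27.5% at 8.00 min and 27.0% at 30.0 min, nearly the same, which says target is one branch of a split (a selectivity) and something unread takes the rest from the start.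

Take the west half-life, 10.0 min, against the east one, and the half-life halves every 6.99 K. For oak that gives 0.116 min and 43.2 half-lives: call the asked time over the half-life at the flask's temperature the half-life count. Ash counts 5.95, larch 0.818 with 56.7% of its substrate left, and birch 0.112 with 92.5% left. So reckon oak finished, with the highest count, and since the share read higher in the east run than in the west, commit to oak coming out highest, above 36.2%.

The forecast gives oak at 38% (34% to 45%), ash 32.5%, larch 11.3% and birch 1.3%, holding that “The target per substrate consumed stays constant within each run”.

The flasks give oak 53.0%, ash 28.0%, larch 11.9% and birch 1.32%, crystals counted in target.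

    substrate ⇌ other conformer (K = 2.60, k = 0.110 min⁻¹, Ea = 84.0 kJ mol⁻¹, ΔH = −59.0 kJ mol⁻¹)
    substrate → target (k = 0.0330 min⁻¹, Ea = 72.0 kJ mol⁻¹)
    other conformer → isomer of the product (k = 0.450 min⁻¹, Ea = 68.0 kJ mol⁻¹)
    crystals ⇌ target, rate k4*(cs4 - [target]) while solid is left; crystals form when [target] > cs4 (solubility = 0.660 mM, k = 1.40 min⁻¹)
    other conformer ⇌ dormant form (K = 2.70, k = 0.0430 min⁻¹, Ea = 90.0 kJ mol⁻¹, ΔH = −60.0 kJ mol⁻¹)
    (constants at 0 °C)

Oak ends with substrate at 0%, as its count of 43.2 says, so its 53.0% is a finished share, and at 0.209 min in oak other conformer is made at 0.839 of the rate it is used up, while dissolved target is made 2.90 times faster than it is used up. The same flask run at 15 °C counts 3.62 half-lives, which leaves 8.12% unreacted against 8.45% of substrate, other conformer and dormant form together simulated, and it ends with target at 24.3% and isomer of the product at 67.3%.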